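Assumption: the target has no stereocentres and no stereogenic double bonds (it is achiral), so "single enantiomer" is taken to mean the one constitution given; nothing has to be resolved or set.

**Retrosynthetic overview**
1. Target 21 ⇐ benzyl ester 20; hydrogenolysis is the only deprotection.
2. Ring A (formed last) ⇐ aryl dec-2-ynoate 14 + Brassard diene 17: [4+2]/aromatisation on the preformed depside ester (proposed new step) makes two ring C–C bonds and unmasks the chelated OH.
3. Depside C(acyl)–O bond ⇐ phenol 13 + dec-2-ynoic acid 4, made while the acyl partner is still an unhindered alkynoic acid.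
4. Ring B (formed first) ⇐ benzyl dec-2-ynoate 6 + 1,1-dimethoxy-3-silyloxydiene 10: the regiocomplementary [4+2]/aromatisation (OMe ortho, OH para to the ester).
5. Both heptyl chains and both carboxyl carbons come from one batch of dec-2-ynoic acid 4 (1-nonyne + CO2); benzyl bromide supplies the ester protecting group.

**Route**

Step 1
Reactants: 1 1-nonyne
Product: 4 dec-2-ynoic acid, via lithium non-1-yn-1-ide 2 (not isolated), via lithium dec-2-ynoate 3 (not isolated)
Conditions: n-BuLi (1.05 equiv), THF, −78 °C; CO2 (g), −78 °C → rt; then 1 M HCl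
Reagents that add atoms: carbon dioxide, O=C=O
Why: Carboxylation of a lithium acetylide with CO2 is a routine, high-yielding route to alk-2-ynoic acids; the batch is divided between steps 2 and 6.

Step 2
Reactants: 4 dec-2-ynoic acid; 5 benzyl bromide
Product: 6 benzyl dec-2-ynoate
Conditions: K2CO3 (1.2 equiv), DMF, rt
Reagents that add atoms: none
Why: SN2 O-alkylation of the potassium carboxylate with benzyl bromide (carboxylate alkylation) gives the benzyl ester; the mild carbonate base at rt neither adds to nor isomerises the ynoate.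

Step 3
Reactants: 7 1,1-dimethoxyethene; 8 acetyl chloride
Product: 9 4,4-dimethoxybut-3-en-2-one
Conditions: pyridine (1.2 equiv), CH2Cl2, 0 °C → rt
Reagents that add atoms: none
Why: C-acylation of the strongly nucleophilic ketene acetal followed by loss of HCl to the base (acylation of a ketene acetal) gives the push–pull acylketene acetal; the base prevents chloride dealkylation of the oxocarbenium ion to methyl acetoacetate.

Step 4
Reactants: 9 4,4-dimethoxybut-3-en-2-one
Product: 10 1,1-dimethoxy-3-(trimethylsilyloxy)buta-1,3-diene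
Conditions: TMSCl, Et3N, ZnCl2 (cat.), PhMe, 40 °C; distil
Reagents that add atoms: chlorotrimethylsilane, C[Si](C)(C)Cl
Why: Soft enolisation and O-silylation of the only enolisable position, the methyl ketone, is the usual silyl dienol ether formation used for Danishefsky-type dienes.

Step 5
Reactants: 6 benzyl dec-2-ynoate; 10 1,1-dimethoxy-3-(trimethylsilyloxy)buta-1,3-diene
Product: 13 benzyl 2-heptyl-4-hydroxy-6-methoxybenzoate, via ketal cycloadduct 11 (not isolated), via aryl trimethylsilyl ether 12 (not isolated)
Conditions: 10 (2.5 equiv), neat, 110 °C, 24 h; then 1 M HCl, THF, rt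
Reagents that add atoms: none
Why: In this normal-demand Diels–Alder/aromatisation (a known reaction type for 1,1-dialkoxy-3-silyloxydienes and acetylenic esters), the CH2 terminus of the diene bonds to the heptyl-bearing β-carbon and the ketal carbon to the α-carbon; 1,4-loss of MeOH then keeps one OMe ortho to the ester and the silyl ether becomes the para OH.

Step 6
Reactants: 13 benzyl 2-heptyl-4-hydroxy-6-methoxybenzoate; 4 dec-2-ynoic acid
Product: 14 benzyl 4-(dec-2-ynoyloxy)-2-heptyl-6-methoxybenzoate
Conditions: DCC (1.1 equiv), DMAP (5 mol %), CH2Cl2, −20 → 0 °C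
Reagents that add atoms: none
Why: Steglich esterification of a phenol flanked by two ring hydrogens with an unhindered alkynoic acid; low temperature and catalytic DMAP suppress conjugate addition to the ynoate.

Step 7
Reactants: 15 methyl (E)-3-methoxybut-2-enoate
Product: 17 1,3-dimethoxy-1-(trimethylsilyloxy)buta-1,3-diene, via lithium dienolate 16 (not isolated)
Conditions: LDA (commercial solution, 1.05 equiv), THF, −78 °C; then TMSCl, −78 °C → rt; distil
Reagents that add atoms: chlorotrimethylsilane, C[Si](C)(C)Cl
Why: γ-Deprotonation of the vinylogous ester and O-silylation of the dienolate is the standard preparation of Brassard's diene.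

Step 8
Reactants: 14 benzyl 4-(dec-2-ynoyloxy)-2-heptyl-6-methoxybenzoate; 17 1,3-dimethoxy-1-(trimethylsilyloxy)buta-1,3-diene
Product: 20 benzyl 2-heptyl-4-[(2-heptyl-6-hydroxy-4-methoxybenzoyl)oxy]-6-methoxybenzoate, via mixed-ketal cycloadduct 18 (not isolated), via depside trimethylsilyl ether 19 (not isolated)
Conditions: 17 (3 equiv), PhMe, 110 °C, sealed tube, 36 h; then 1 M HCl, THF, 0 °C → rt
Reagents that add atoms: none
Why: Proposed new method: a depside-forming Diels–Alder/aromatisation benzannulation in which the ester group of the alkynoate is the complete B ring. The aryloxy group (a poorer donor than alkoxy) lowers the ynoate LUMO; the largest HOMO coefficient of the 1,1,3-trioxygenated diene (its CH2 terminus) bonds to the heptyl-bearing β-carbon while the ketene-acetal carbon bonds to the α-carbon, so orbital polarisation fixes heptyl and OH flanking the carbonyl with OMe para. Cycloadduct 18 aromatises by 1,4-loss of MeOH (which the excess silyl ketene acetal takes up, so it cannot methanolyse the aryl ester), and silyl ether 19 is cleaved on work-up to the chelated phenol. The closest known reaction type is the Diels–Alder/aromatisation of Brassard- and Danishefsky-type dienes with alkyl alk-2-ynoates and haloquinones (as in step 5); it has not been shown on an aryl alkynoate to build the acyl ring of a depside on an existing ester bond.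

Step 9
Reactants: 20 benzyl 2-heptyl-4-[(2-heptyl-6-hydroxy-4-methoxybenzoyl)oxy]-6-methoxybenzoate
Product: 21 2-heptyl-4-[(2-heptyl-6-hydroxy-4-methoxybenzoyl)oxy]-6-methoxybenzoic acid
Conditions: H2 (1 atm), 10% Pd/C, EtOAc, rt
Reagents that add atoms: none
Why: Hydrogenolysis of the benzyl ester leaves the aryl ester, the aryl methyl ethers and the phenol untouched, and no reducible C–C multiple bond remains.

**Compound list**
1 | 1-nonyne | CCCCCCCC#C | starting material
2 | lithium non-1-yn-1-ide | CCCCCCCC#C[Li] | intermediate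
3 | lithium dec-2-ynoate | CCCCCCCC#CC(=O)[O-].[Li+] | intermediate
4 | dec-2-ynoic acid | CCCCCCCC#CC(=O)O | intermediate
5 | benzyl bromide | BrCc1ccccc1 | starting material
6 | benzyl dec-2-ynoate | CCCCCCCC#CC(=O)OCc1ccccc1 | intermediate
7 | 1,1-dimethoxyethene (ketene dimethyl acetal) | C=C(OC)OC | starting material
8 | acetyl chloride | CC(=O)Cl | starting material
9 | 4,4-dimethoxybut-3-en-2-one | CC(=O)C=C(OC)OC | intermediate
10 | 1,1-dimethoxy-3-(trimethylsilyloxy)buta-1,3-diene | C=C(O[Si](C)(C)C)C=C(OC)OC | intermediate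
11 | ketal cycloadduct: benzyl 2-heptyl-6,6-dimethoxy-4-(trimethylsilyloxy)cyclohexa-1,4-diene-1-carboxylate | CCCCCCCC1=C(C(=O)OCc2ccccc2)C(OC)(OC)C=C(O[Si](C)(C)C)C1 | intermediate
12 | aryl trimethylsilyl ether: benzyl 2-heptyl-6-methoxy-4-(trimethylsilyloxy)benzoate | CCCCCCCc1cc(O[Si](C)(C)C)cc(OC)c1C(=O)OCc1ccccc1 | intermediate
13 | benzyl 2-heptyl-4-hydroxy-6-methoxybenzoate | CCCCCCCc1cc(O)cc(OC)c1C(=O)OCc1ccccc1 | intermediate
14 | benzyl 4-(dec-2-ynoyloxy)-2-heptyl-6-methoxybenzoate | CCCCCCCC#CC(=O)Oc1cc(CCCCCCC)c(C(=O)OCc2ccccc2)c(OC)c1 | intermediate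
15 | methyl (E)-3-methoxybut-2-enoate | CO/C(C)=C/C(=O)OC | starting material
16 | lithium dienolate: lithium 1,3-dimethoxybuta-1,3-dien-1-olate | C=C(OC)C=C(OC)O[Li] | intermediate
17 | 1,3-dimethoxy-1-(trimethylsilyloxy)buta-1,3-diene (Brassard diene; C1=C2 geometry immaterial, E/Z mixture usable) | C=C(OC)C=C(OC)O[Si](C)(C)C | intermediate
18 | mixed-ketal cycloadduct: benzyl 2-heptyl-4-{[2-heptyl-4,6-dimethoxy-6-(trimethylsilyloxy)cyclohexa-1,4-diene-1-carbonyl]oxy}-6-methoxybenzoate (racemic at the ketal carbon, lost on aromatisation) | CCCCCCCC1=C(C(=O)Oc2cc(CCCCCCC)c(C(=O)OCc3ccccc3)c(OC)c2)C(OC)(O[Si](C)(C)C)C=C(OC)C1 | intermediate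
19 | depside trimethylsilyl ether: benzyl 2-heptyl-4-{[2-heptyl-4-methoxy-6-(trimethylsilyloxy)benzoyl]oxy}-6-methoxybenzoate | CCCCCCCc1cc(OC)cc(O[Si](C)(C)C)c1C(=O)Oc1cc(CCCCCCC)c(C(=O)OCc2ccccc2)c(OC)c1 | intermediate
20 | benzyl 2-heptyl-4-[(2-heptyl-6-hydroxy-4-methoxybenzoyl)oxy]-6-methoxybenzoate | CCCCCCCc1cc(OC)cc(O)c1C(=O)Oc1cc(CCCCCCC)c(C(=O)OCc2ccccc2)c(OC)c1 | intermediate
21 | 2-heptyl-4-[(2-heptyl-6-hydroxy-4-methoxybenzoyl)oxy]-6-methoxybenzoic acid (CNP0128141.0) | CCCCCCCc1cc(OC)cc(O)c1C(=O)Oc1cc(CCCCCCC)c(C(=O)O)c(OC)c1 | target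

**Step count**
Total steps: 9. Longest linear sequence: 6 steps (1 → 4 → 6 → 13 → 14 → 20 → 21 by steps 1, 2, 5, 6, 8, 9; the diene branch 7 → 9 → 10 → 13 by steps 3, 4, 5 is equally long).

**Three steps most likely to fail**

Step 8 (the proposed new benzannulation). The β-alkyl ynoate may react too slowly, or the aryl ester may be cleaved before cycloaddition. The fallback uses only known chemistry, makes the acyl ring separately and forms the ester bond last; it sets out from 13 and comes back to the route at 20. Phenol 13 is O-methylated (MeI, K2CO3, acetone) to benzyl 2-heptyl-4,6-dimethoxybenzoate F1. BCl3 (CH2Cl2, −78 °C) then removes only the methyl ether ortho to the ester carbonyl through the six-membered boron chelate and gives benzyl 2-heptyl-6-hydroxy-4-methoxybenzoate F2. Hydrogenolysis (H2, Pd/C, EtOAc) gives 2-heptyl-6-hydroxy-4-methoxybenzoic acid F3. F3 and a second portion of 13 are joined by the classical depside coupling through the mixed trifluoroacetic anhydride (TFAA, toluene, rt), which tolerates the chelated ortho-OH, to give 20.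

Step 5 (ring B by Diels–Alder/aromatisation). Diene 10 is sensitive and the alkyl ynoate is a sluggish dienophile. The fallback replaces the pericyclic step by an anionic Michael–Dieckmann annulation with regiocontrol by selective protection; it sets out from 6 and comes back at 13. Lindlar semihydrogenation (H2, Pd/CaCO3–Pb, quinoline) gives benzyl (Z)-dec-2-enoate F4. Michael addition of benzyl acetoacetate and Dieckmann closure of its acetyl methyl onto the enoate ester (t-BuOK, t-BuOH, reflux; the classical dihydroresorcylate synthesis) gives benzyl 6-heptyl-2,4-dioxocyclohexane-1-carboxylate F5. Br2 in DMF (0 → 80 °C) aromatises it to benzyl 2-heptyl-4,6-dihydroxybenzoate F6. The non-chelated 4-OH is allylated selectively (allyl bromide, K2CO3, acetone, rt) to benzyl 4-(allyloxy)-2-heptyl-6-hydroxybenzoate F7. The chelated OH is methylated (MeI, K2CO3, DMF, 50 °C) to benzyl 4-(allyloxy)-2-heptyl-6-methoxybenzoate F8. Pd(PPh3)4/morpholine (THF, rt) removes the allyl group and gives 13.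

Step 3 (acylation of the ketene acetal). Ketene formation from acetyl chloride or hydrolysis of the product may lower the yield. The fallback builds the ketene acetal by vinylic substitution instead; it sets out from 8 and comes back at 9. AlCl3-mediated addition of acetyl chloride 8 to 1,1-dichloroethene (CH2Cl2, 0 °C → rt) gives 4,4,4-trichlorobutan-2-one F9, which loses HCl on distillation to give 4,4-dichlorobut-3-en-2-one F10. Addition–elimination of both vinylic chlorides with NaOMe (2 equiv, MeOH, 0 °C) gives 9.

**Further compounds**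
F1 | step 8 | benzyl 2-heptyl-4,6-dimethoxybenzoate | CCCCCCCc1cc(OC)cc(OC)c1C(=O)OCc1ccccc1
F2 | step 8 | benzyl 2-heptyl-6-hydroxy-4-methoxybenzoate | CCCCCCCc1cc(OC)cc(O)c1C(=O)OCc1ccccc1
F3 | step 8 | 2-heptyl-6-hydroxy-4-methoxybenzoic acid | CCCCCCCc1cc(OC)cc(O)c1C(=O)O
F4 | step 5 | benzyl (Z)-dec-2-enoate | CCCCCCC/C=C\C(=O)OCc1ccccc1
F5 | step 5 | benzyl 6-heptyl-2,4-dioxocyclohexane-1-carboxylate (racemic, keto/enol mixture) | CCCCCCCC1CC(=O)CC(=O)C1C(=O)OCc1ccccc1
F6 | step 5 | benzyl 2-heptyl-4,6-dihydroxybenzoate | CCCCCCCc1cc(O)cc(O)c1C(=O)OCc1ccccc1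
F7 | step 5 | benzyl 4-(allyloxy)-2-heptyl-6-hydroxybenzoate | C=CCOc1cc(CCCCCCC)c(C(=O)OCc2ccccc2)c(O)c1
F8 | step 5 | benzyl 4-(allyloxy)-2-heptyl-6-methoxybenzoate | C=CCOc1cc(CCCCCCC)c(C(=O)OCc2ccccc2)c(OC)c1
F9 | step 3 | 4,4,4-trichlorobutan-2-one | CC(=O)CC(Cl)(Cl)Cl
F10 | step 3 | 4,4-dichlorobut-3-en-2-one | CC(=O)C=C(Cl)Cl
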